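## Analysis of the target

The target is an isoflavone, 7-hydroxy-6-methoxy-3-(3,4,5-trimethoxyphenyl)chromen-4-one: a benzo ring A fused to a 4-pyranone ring C, with ring B (3,4,5-trimethoxyphenyl) on C3. It has no stereocenter. The only geometric question arises in an acyclic intermediate, where the aryloxy and carboxyl groups must be cis on the future C2=C3 bond. Five oxygen substituents sit on the two benzene rings; four are methyl ethers and only the one on C7, next to the C6 methoxy group, is a free phenol. Ring C is a vinylogous ester that hydroxide or alkoxide opens at C2. Ring B is very electron-rich, and its central methoxy group is the one most exposed to Lewis acids. The difficulty therefore lies in the placement of the ring A oxygens (6,7 and not 7,8) and in freeing exactly one of five ether oxygens. The strategy rests on C4a of ring A: it is ortho to C8a, which carries O1, and para to the C7 oxygen, and its neighbour C5 bears only hydrogen. An acyl cation held on the tether O1–C2=C3 therefore has one activated, unhindered carbon within reach, and bonding there forms C4–C4a and closes ring C.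

## Retrosynthetic reasoning

**15 ⇒ 14 (O–alkyl bond at C7).** The C7 hydroxyl is masked as the isopropyl ether 14. A mask is needed for two reasons. The phenol partner must offer a single nucleophilic oxygen when the two halves are joined, and a free hydroxyl para to the acylation site would itself be acylated or sulfonylated in the ring-closing medium. A secondary alkyl ether survives base, peracid and anhydrous strong acid, and a Lewis acid removes it faster than it removes methyl. The forward step must cleave one ether out of five.

**14 ⇒ 12 (C4–C4a).** Ring C is opened at the bond between the carbonyl carbon and ring A. This cut is chosen because C4a is an unfunctionalized arene C–H, so no halogen or metal handle is needed, and it turns the ketone into a carboxylic acid. The acyclic acid 12 already holds every carbon and oxygen of the target. The forward reaction has to activate the acid (as the mixed anhydride 13) and direct the acyl carbon to the ring carbon para to the isopropoxy group and not to the other ortho carbon, which lies between two oxygens. Ring closure needs the aryloxy and carboxyl groups cis, which is the Z geometry of 12.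

**12 ⇒ 11 (ester C–O).** The acid is traced to its methyl ester 11. The ester is cleaved before ring C exists, because hydroxide would open the pyranone of 14 at C2; the open-chain aryloxyacrylate is less exposed.

**11 ⇒ 10 + 5 (C3–O).** The vinylic carbon–oxygen bond is cut. This divides the molecule into two halves of similar size, each derived from one commercial arene: the enol sulfonate 10 carries ring B and the three-carbon unit C2–C3–C4, and the phenol 5 carries ring A. The forward reaction is an addition–elimination at C3, which should keep the geometry of 10.

**10 ⇒ 9 ⇒ 7 + 8, and 7 ⇒ 6.** The sulfonate 10 is the O-sulfonylated enol 9. The bond between the aryl-bearing carbon and the formyl carbon of 9 (the future C3–C2 bond) is cut to the arylacetate 7 and the one-carbon ester 8, a crossed Claisen condensation. The ester 7 comes from the commercial acid 6, since a carboxylate cannot be C-formylated in this way.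

**5 ⇒ 4 ⇒ 3 ⇒ 1 + 2.** The phenolic oxygen of 5, the future O1, is traced through the formate 4 to the formyl carbon of aldehyde 3 by an oxidative aryl migration. Aldehyde 3 is the O-alkylation product of 1 with 2. In 1 the two ring oxygens are already differentiated: the free hydroxyl is the one that becomes the C7 oxygen, the methoxy group becomes C6–OMe, and the aldehyde carbon marks the position of O1.

## Alternatives that were turned down

**Alternative 1: ring A by cycloaddition.**
- Disconnection: ring A is cut at C5–C6 and C4a–C8a into the terminal alkynyl ketone A2, 1-(3,4,5-trimethoxyphenyl)but-3-yn-2-one, and the tetraoxygenated diene A3, (1Z,3Z)-1,4-dimethoxy-1,3-bis(trimethylsilyloxy)buta-1,3-diene.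
- Forward key step: Diels–Alder addition of A3 across the triple bond of A2. Acid then removes methanol and the silyl groups and leaves the deoxybenzoin A1, 1-(2,4-dihydroxy-5-methoxyphenyl)-2-(3,4,5-trimethoxyphenyl)ethanone. A one-carbon insertion at the benzylic carbon would then close ring C.
- For: the polarization of the partners fixes the regiochemistry, since the methoxy-bearing nucleophilic terminus of A3 bonds to the β-carbon of A2. A1 also reaches the target without any protecting group, and on that point this plan is stronger than the chosen one.
- Against: A3 is a hydrolytically labile bis-silyl ketene acetal that must be made and used at once. A2 has a methylene group activated by both the carbonyl and an electron-rich arene next to an unhindered ynone, so allene formation and Michael oligomerization threaten. The benzene ring assembled with this effort carries a pattern that commercial arenes already have.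
- Comparison: the chosen strategy pays one deprotection step and in return uses only bench-stable intermediates and builds no ring that can be bought.

**Alternative 2: enamine acylation and cyclization.**
- Disconnection: ring C is cut at C3–C4 and O1–C2 into the enamine A5, 4-[(E)-2-(3,4,5-trimethoxyphenyl)ethenyl]morpholine, and the acid chloride A6, 2-(acetyloxy)-4-(benzyloxy)-5-methoxybenzoyl chloride.
- Forward key step: C-acylation of A5 at its aryl-bearing carbon by A6. On acidic work-up the freed phenol adds to the iminium carbon and morpholine leaves, giving A4, 7-(benzyloxy)-6-methoxy-3-(3,4,5-trimethoxyphenyl)chromen-4-one. Hydrogenolysis over Pd/C would finish.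
- For: two bonds of ring C form in one flask. The ring A pattern is fixed in A6 before ring closure, so the key step has no regiochemical question. Hydrogenolysis of a benzyl ether cannot touch a methyl ether. On these three points it is as strong as or stronger than the chosen plan.
- Against: A5 derives from an enolizable arylacetaldehyde that condenses with itself and oxidizes in air, and as a styryl enamine it is a weak carbon nucleophile. A6 needs a tetrasubstituted salicylic acid that is not an article of commerce and costs several steps. Its acetate can be transferred to the enamine or to morpholine in place of the wanted C-acylation.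
- Comparison: the overall length is no shorter. The chosen strategy offers robust intermediates, and its one regiochemical question is settled by the substitution pattern itself.

**Alternative 3: ring A by cyclobutenone ring expansion.**
- Disconnection: ring A is cut at C4a–C8a and traced to the 4-alkenylcyclobutenone A8, 4-[(E)-3-(tert-butyldimethylsilyloxy)-4-(3,4,5-trimethoxyphenyl)but-1-enyl]-4-methoxy-3-(propan-2-yloxy)cyclobut-2-en-1-one.
- Forward key step: heating opens A8 to a dienylketene, whose ketene carbon bonds to the alkene terminus in a 6π electrocyclization. Tautomerization gives the phenol A7, 2-[1-(tert-butyldimethylsilyloxy)-2-(3,4,5-trimethoxyphenyl)ethyl]-4-methoxy-5-(propan-2-yloxy)phenol (racemic).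
- For: every ring A substituent is placed by the connectivity of the four-membered ring, so no electrophilic substitution and no directing effect is relied on. In regiochemical certainty it is stronger than the chosen plan.
- Against: A8 needs a squaric ester with two different alkoxy groups, a reduction to place hydrogen on one ring carbon, and a low-temperature addition of an alkenylmetal reagent. After the key step, desilylation, oxidation of the carbinol, one-carbon insertion with ring closure and removal of the isopropyl group are still to come. A stereocenter is made only to be destroyed.
- Comparison: the chosen strategy reaches the same oxygen pattern from a commercial benzaldehyde in two steps and closes ring C directly at the right oxidation level.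

Key step: step 8

Assumption: 9, 10, 11, 12 and 13 are drawn as the Z isomers, with the oxygen substituent on C3 cis to the carboxyl carbon, which the chelation-controlled sulfonylation and a stereoretentive substitution should favour. Any E isomer formed alongside is carried forward, because the acid of step 8 equilibrates the double bond.

## Route

**Step 1**
Reactants: 1 isovanillin (3-hydroxy-4-methoxybenzaldehyde); 2 2-bromopropane
Product: 3 4-methoxy-3-(propan-2-yloxy)benzaldehyde
Conditions: K2CO3, DMF, 70 °C
Reagents that add atoms: none
Why: Williamson ether synthesis (SN2 O-alkylation) at the only acidic site of 1; the secondary bromide reacts acceptably in DMF, and elimination to propene only consumes excess 2.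

**Step 2**
Reactants: 3 4-methoxy-3-(propan-2-yloxy)benzaldehyde
Product: 5 4-methoxy-3-(propan-2-yloxy)phenol, via aryl formate 4 (not isolated)
Conditions: mCPBA, CH2Cl2, rt; then K2CO3 (cat.), MeOH, rt
Reagents that add atoms: 3-chloroperoxybenzoic acid (mCPBA), O=C(OO)c1cccc(Cl)c1
Why: Baeyer–Villiger oxidation of an electron-rich benzaldehyde (Dakin-type): the aryl group, activated by its para methoxy group, migrates in preference to hydride and gives the formate 4. Base-catalysed methanolysis of this labile aryl formate frees the phenol without touching the ethers.

**Step 3**
Reactants: 6 2-(3,4,5-trimethoxyphenyl)acetic acid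
Product: 7 methyl 2-(3,4,5-trimethoxyphenyl)acetate
Conditions: MeOH, H2SO4 (cat.), reflux
Reagents that add atoms: methanol, CO
Why: Fischer esterification driven by the excess of methanol; the ester is needed because step 4 requires an ester enolate and not a carboxylate.

**Step 4**
Reactants: 7 methyl 2-(3,4,5-trimethoxyphenyl)acetate; 8 methyl formate
Product: 9 methyl (Z)-3-hydroxy-2-(3,4,5-trimethoxyphenyl)prop-2-enoate (hydrogen-bonded enol of the α-formyl ester)
Conditions: NaH, THF, 0 °C → rt; then aq. HCl
Reagents that add atoms: none
Why: Crossed Claisen condensation (C-formylation): the benzylic ester enolate attacks the non-enolizable formate, and deprotonation of the acidic product to its sodium enolate drives the equilibrium. Acidification should give 9 as the chelated Z enol in equilibrium with its aldehyde tautomer.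

**Step 5**
Reactants: 9 methyl (Z)-3-hydroxy-2-(3,4,5-trimethoxyphenyl)prop-2-enoate
Product: 10 methyl (Z)-3-[(4-methylbenzenesulfonyl)oxy]-2-(3,4,5-trimethoxyphenyl)prop-2-enoate
Conditions: TsCl, N-methylimidazole, LiOH, MeCN, 0 °C
Reagents that add atoms: 4-methylbenzenesulfonyl chloride (TsCl), Cc1ccc(cc1)S(=O)(=O)Cl
Why: O-sulfonylation of a 1,3-dicarbonyl enolate: the lithium cation chelates the enolate oxygen and the ester carbonyl and so holds the oxygen cis to the ester. N-Methylimidazole delivers the sulfonyl group as an N-sulfonylimidazolium salt, so the Z enol tosylate should result.

**Step 6**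
Reactants: 10 methyl (Z)-3-[(4-methylbenzenesulfonyl)oxy]-2-(3,4,5-trimethoxyphenyl)prop-2-enoate; 5 4-methoxy-3-(propan-2-yloxy)phenol
Product: 11 methyl (Z)-3-[4-methoxy-3-(propan-2-yloxy)phenoxy]-2-(3,4,5-trimethoxyphenyl)prop-2-enoate
Conditions: K2CO3, DMF, 0 °C → rt
Reagents that add atoms: none
Why: Nucleophilic vinylic substitution by addition–elimination: the phenoxide of 5 adds to C3 of the β-sulfonyloxyacrylate and the ester enolate expels tosylate. C2 bears no hydrogen, so no elimination–addition path exists, and with so good a leaving group expulsion should outrun bond rotation and keep the Z geometry.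

**Step 7**
Reactants: 11 methyl (Z)-3-[4-methoxy-3-(propan-2-yloxy)phenoxy]-2-(3,4,5-trimethoxyphenyl)prop-2-enoate
Product: 12 (Z)-3-[4-methoxy-3-(propan-2-yloxy)phenoxy]-2-(3,4,5-trimethoxyphenyl)prop-2-enoic acid
Conditions: LiOH, THF/MeOH/H2O, 0 °C → rt; then aq. HCl to pH 3, 0 °C
Reagents that add atoms: lithium hydroxide, [Li+].[OH-]
Why: Ester saponification by acyl–oxygen cleavage; conjugate attack at C3 is held back by donation from the aryloxy oxygen and by the aryl group on C2. Cold, mild acidification should liberate the acid without hydrolysing the enol ether.

**Step 8**
Reactants: 12 (Z)-3-[4-methoxy-3-(propan-2-yloxy)phenoxy]-2-(3,4,5-trimethoxyphenyl)prop-2-enoic acid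
Product: 14 6-methoxy-7-(propan-2-yloxy)-3-(3,4,5-trimethoxyphenyl)chromen-4-one, via acyl methanesulfonate 13 (not isolated)
Conditions: Eaton's reagent (P2O5 in MeSO3H, about 1:10 w/w), rt → 50 °C
Reagents that add atoms: none
Why: Intramolecular Friedel–Crafts acylation, the acid-mediated cycloacylation of a 3-aryloxyacrylic acid that is the established way from such acids to chromones. The reagent converts the carboxyl group of 12 into the mixed anhydride 13, which ionizes to an acylium ion; its carbon (C4) is attacked by the ring A carbon ortho to the ether oxygen and para to the isopropoxy group (C4a), and loss of a proton restores the arene. Ring C closes as a six-membered ring by electrophilic aromatic substitution, exo with respect to the acylium C≡O bond (6-exo-dig), which requires the aryloxy and carboxyl groups cis on C2=C3 as in the Z acid. Any E isomer should be funnelled into the reactive form, because the strong acid protonates the enol ether at C2 reversibly and so allows rotation about C2–C3. No stereocenter is formed. The step needs regioselectivity between the two carbons ortho to the aryloxy oxygen: the one para to the isopropoxy group is the more activated and is flanked by hydrogen, whereas the other lies between two oxygen substituents, so the 6,7-dioxygenated chromone and not the 7,8 isomer should form. It also needs chemoselectivity: ring B cannot be reached from the tether (a four-membered ring would result), and the secondary alkyl ether and the methyl ethers should tolerate the anhydrous acid at moderate temperature where a benzyl ether would not. The product is a vinylogous ester deactivated toward further acylation and should be stable in the medium.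

**Step 9**
Reactants: 14 6-methoxy-7-(propan-2-yloxy)-3-(3,4,5-trimethoxyphenyl)chromen-4-one
Product: 15 7-hydroxy-6-methoxy-3-(3,4,5-trimethoxyphenyl)chromen-4-one
Conditions: BCl3 (3 equiv), CH2Cl2, −78 → 0 °C; then MeOH, aq. NaHCO3
Reagents that add atoms: none
Why: Lewis acid-mediated ether cleavage: the BCl3 complex of the secondary isopropyl ether ionizes and loses 2-chloropropane far faster than chloride attacks a methyl group in an SN2 sense. No methoxy group is ortho or peri to the carbonyl (C5 bears hydrogen), so no chelation-assisted demethylation is expected, and low temperature protects the central methoxy group of ring B.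

## Compound list

1 | isovanillin (3-hydroxy-4-methoxybenzaldehyde) | COc1ccc(C=O)cc1O | starting material
2 | 2-bromopropane | CC(C)Br | starting material
3 | 4-methoxy-3-(propan-2-yloxy)benzaldehyde | COc1ccc(C=O)cc1OC(C)C | intermediate
4 | 4-methoxy-3-(propan-2-yloxy)phenyl formate | COc1ccc(OC=O)cc1OC(C)C | intermediate
5 | 4-methoxy-3-(propan-2-yloxy)phenol | COc1ccc(O)cc1OC(C)C | intermediate
6 | 2-(3,4,5-trimethoxyphenyl)acetic acid | COc1cc(CC(=O)O)cc(OC)c1OC | starting material
7 | methyl 2-(3,4,5-trimethoxyphenyl)acetate | COC(=O)Cc1cc(OC)c(OC)c(OC)c1 | intermediate
8 | methyl formate | COC=O | starting material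
9 | methyl (Z)-3-hydroxy-2-(3,4,5-trimethoxyphenyl)prop-2-enoate | O/C=C(\C(=O)OC)c1cc(OC)c(OC)c(OC)c1 | intermediate
10 | methyl (Z)-3-[(4-methylbenzenesulfonyl)oxy]-2-(3,4,5-trimethoxyphenyl)prop-2-enoate | Cc1ccc(cc1)S(=O)(=O)O/C=C(\C(=O)OC)c1cc(OC)c(OC)c(OC)c1 | intermediate
11 | methyl (Z)-3-[4-methoxy-3-(propan-2-yloxy)phenoxy]-2-(3,4,5-trimethoxyphenyl)prop-2-enoate | COc1ccc(O/C=C(\C(=O)OC)c2cc(OC)c(OC)c(OC)c2)cc1OC(C)C | intermediate
12 | (Z)-3-[4-methoxy-3-(propan-2-yloxy)phenoxy]-2-(3,4,5-trimethoxyphenyl)prop-2-enoic acid | COc1ccc(O/C=C(\C(=O)O)c2cc(OC)c(OC)c(OC)c2)cc1OC(C)C | intermediate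
13 | methanesulfonic (Z)-3-[4-methoxy-3-(propan-2-yloxy)phenoxy]-2-(3,4,5-trimethoxyphenyl)prop-2-enoic anhydride | COc1ccc(O/C=C(\C(=O)OS(C)(=O)=O)c2cc(OC)c(OC)c(OC)c2)cc1OC(C)C | intermediate
14 | 6-methoxy-7-(propan-2-yloxy)-3-(3,4,5-trimethoxyphenyl)chromen-4-one | COc1cc2c(=O)c(-c3cc(OC)c(OC)c(OC)c3)coc2cc1OC(C)C | intermediate
15 | 7-hydroxy-6-methoxy-3-(3,4,5-trimethoxyphenyl)chromen-4-one | COc1cc2c(=O)c(-c3cc(OC)c(OC)c(OC)c3)coc2cc1O | target

## Step count and least certain steps

Total: 9 steps. Longest linear sequence: 7 steps (steps 3 to 9, from 6); the phenol branch (steps 1 and 2) joins at step 6.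

**Step 8 (key step).** The isopropyl group may be lost in the acid before ring closure, followed by O-sulfonylation of the freed phenol. An E-configured acid may equilibrate slowly. At high concentration the acylium ion may acylate ring B of a second molecule. Fallback: change the order of bond formation, setting out from 5 and 6. Heating them in BF3·OEt2 (80 °C) should acylate the phenol ortho to its hydroxyl, at the same carbon para to the isopropoxy group, and give 1-[2-hydroxy-5-methoxy-4-(propan-2-yloxy)phenyl]-2-(3,4,5-trimethoxyphenyl)ethan-1-one F1. N,N-Dimethylformamide dimethyl acetal (toluene, 90 °C) then adds the one-carbon unit at the benzylic carbon, and the phenol closes ring C with loss of dimethylamine. This comes back to the route at 14.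

**Step 6.** The phenoxide may attack sulfur instead of C3, which transfers the sulfonyl group to the phenol and returns the enolate of 9. Reversible addition of phenoxide to the product may erode the alkene geometry. Fallback: setting out from 9, oxalyl chloride and DMF in CH2Cl2 (Vilsmeier conditions) should give methyl (Z)-3-chloro-2-(3,4,5-trimethoxyphenyl)prop-2-enoate F2, whose leaving group can be displaced only at carbon; either geometric isomer serves. With 5 and K2CO3 in DMF it comes back to the route at 11.

**Step 7.** Hydroxide may add to C3 and expel the phenoxide, followed by deformylation; the enol ether may also hydrolyse during acidification. Fallback: leave out the free acid. Setting out from 11, the ester is heated directly in Eaton's reagent, where the protonated ester loses methanol and gives the same acylium ion, and the route is rejoined at 14. No new compound is made.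

**Step 9.** Dealkylation may go too far: BCl3 can reach the central methyl ether of ring B through chelation between neighbouring methoxy oxygens if the temperature or the excess is not controlled. Fallback: dispense with the protecting group. Setting out from 6, acylation of commercial 4-methoxybenzene-1,3-diol F3 in BF3·OEt2 (80 °C) should occur ortho to one hydroxyl and para to the other and give 1-(2,4-dihydroxy-5-methoxyphenyl)-2-(3,4,5-trimethoxyphenyl)ethan-1-one F4, the same compound as A1. BF3·OEt2, DMF and MeSO2Cl (70 °C) then insert the one-carbon unit and close ring C with the second hydroxyl left free, which comes back to the route at 15.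

## Further compounds

F1 | step 8 | 1-[2-hydroxy-5-methoxy-4-(propan-2-yloxy)phenyl]-2-(3,4,5-trimethoxyphenyl)ethan-1-one | COc1cc(C(=O)Cc2cc(OC)c(OC)c(OC)c2)c(O)cc1OC(C)C
F2 | step 6 | methyl (Z)-3-chloro-2-(3,4,5-trimethoxyphenyl)prop-2-enoate | Cl/C=C(\C(=O)OC)c1cc(OC)c(OC)c(OC)c1
F0 | step 7 | none | none
F3 | step 9 | 4-methoxybenzene-1,3-diol | COc1ccc(O)cc1O
F4 | step 9 | 1-(2,4-dihydroxy-5-methoxyphenyl)-2-(3,4,5-trimethoxyphenyl)ethan-1-one | COc1cc(C(=O)Cc2cc(OC)c(OC)c(OC)c2)c(O)cc1O
A1 | alternative 1 | 1-(2,4-dihydroxy-5-methoxyphenyl)-2-(3,4,5-trimethoxyphenyl)ethanone | COc1cc(C(=O)Cc2cc(OC)c(OC)c(OC)c2)c(O)cc1O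
A2 | alternative 1 | 1-(3,4,5-trimethoxyphenyl)but-3-yn-2-one | C#CC(=O)Cc1cc(OC)c(OC)c(OC)c1
A3 | alternative 1 | (1Z,3Z)-1,4-dimethoxy-1,3-bis(trimethylsilyloxy)buta-1,3-diene | CO/C=C(O[Si](C)(C)C)/C=C(/OC)O[Si](C)(C)C
A4 | alternative 2 | 7-(benzyloxy)-6-methoxy-3-(3,4,5-trimethoxyphenyl)chromen-4-one | COc1cc2c(=O)c(-c3cc(OC)c(OC)c(OC)c3)coc2cc1OCc1ccccc1
A5 | alternative 2 | 4-[(E)-2-(3,4,5-trimethoxyphenyl)ethenyl]morpholine | COc1cc(/C=C/N2CCOCC2)cc(OC)c1OC
A6 | alternative 2 | 2-(acetyloxy)-4-(benzyloxy)-5-methoxybenzoyl chloride | CC(=O)Oc1cc(OCc2ccccc2)c(OC)cc1C(Cl)=O
A7 | alternative 3 | 2-[1-(tert-butyldimethylsilyloxy)-2-(3,4,5-trimethoxyphenyl)ethyl]-4-methoxy-5-(propan-2-yloxy)phenol (racemic) | COc1cc(C(Cc2cc(OC)c(OC)c(OC)c2)O[Si](C)(C)C(C)(C)C)c(O)cc1OC(C)C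
A8 | alternative 3 | 4-[(E)-3-(tert-butyldimethylsilyloxy)-4-(3,4,5-trimethoxyphenyl)but-1-enyl]-4-methoxy-3-(propan-2-yloxy)cyclobut-2-en-1-one (racemic, mixture of diastereomers) | COC1(/C=C/C(Cc2cc(OC)c(OC)c(OC)c2)O[Si](C)(C)C(C)(C)C)C(=O)C=C1OC(C)C
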